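The target is disconnected at the O–C bond that would join the ortho phenol oxygen (on aryl C2′) to the carbinol carbon C2 next to the aryl ketone, so the aroyl carbinol is treated as a ring-opened benzofuran-3(2H)-one. The precursor is the racemic cyclic hemiketal 2-farnesyl-2,6-dihydroxybenzofuran-3(2H)-one, assembled from 6-hydroxybenzofuranone by C2 farnesylation and C2 hydroxylation. In one operation the key step opens the furanone ring to an achiral 1-aryl-1,2-diketone and reduces its alkyl-side carbonyl with a chiral ruthenium hydride. Both hemiketal enantiomers therefore converge on the (R)-ketol, and the labile stereocentre is formed last.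

Key step: step 6

Remark on the chemistry: compounds 5, 6 and 7 are racemic at C2 by design, and hemiketal 7 is assumed to rest in the closed form and to open reversibly under mild acid-base catalysis.

Step 1
Reactants: 1 6-hydroxybenzofuran-3(2H)-one
Product: 2 6-(tert-butyldimethylsilyloxy)benzofuran-3(2H)-one
Conditions: TBSCl, imidazole, DMF, 0 °C to rt
Reagents that add atoms: tert-butyldimethylsilyl chloride, CC(C)(C)[Si](C)(C)Cl
Why: O-silylation of the acidic 6-phenol (para to the ketone) with a silyl chloride and imidazole is a standard protection and removes the only acidic O–H before the two enolate steps.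

Step 2
Reactants: 3 (2E,6E)-farnesol
Product: 4 (2E,6E)-farnesyl bromide
Conditions: PBr3 (0.4 equiv), Et2O, −10 to 0 °C; cold NaHCO3 wash, concentrated below 20 °C, used crude at once
Reagents that add atoms: phosphorus tribromide, BrP(Br)Br
Why: Bromination of a primary allylic alcohol with PBr3 in cold ether is an SN2 displacement on the phosphite ester at the primary carbon, so the position and E geometry of the C2=C3 alkene should be kept.

Step 3
Reactants: 2 6-(tert-butyldimethylsilyloxy)benzofuran-3(2H)-one; 4 (2E,6E)-farnesyl bromide
Product: 5 (±)-2-[(2E,6E)-farnesyl]-6-(tert-butyldimethylsilyloxy)benzofuran-3(2H)-one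
Conditions: 2 (1.3 equiv), LiN(SiMe3)2 (1.25 equiv), THF, −78 °C; then 4 (1.0 equiv), −78 to −20 °C, Ar, no dipolar cosolvent
Reagents that add atoms: none
Why: This is an SN2 alkylation of a ketone lithium enolate by a primary allylic bromide, in which the tight Li–O pair in plain THF and the soft electrophile should direct attack to C2 rather than to oxygen, direct displacement keeps the alkene geometry, the excess of enolate limits a second alkylation, and C2 is formed racemic.

Step 4
Reactants: 5 (±)-2-[(2E,6E)-farnesyl]-6-(tert-butyldimethylsilyloxy)benzofuran-3(2H)-one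
Product: 6 (±)-2-[(2E,6E)-farnesyl]-2-hydroxy-6-(tert-butyldimethylsilyloxy)benzofuran-3(2H)-one
Conditions: KN(SiMe3)2 (1.05 equiv), THF, −78 °C; 2-(phenylsulfonyl)-3-phenyloxaziridine (1.3 equiv), −78 °C; AcOH quench at −78 °C
Reagents that add atoms: 2-(phenylsulfonyl)-3-phenyloxaziridine, O=S(=O)(c1ccccc1)N1OC1c1ccccc1
Why: In this Davis enolate hydroxylation the potassium enolate attacks the oxaziridine oxygen in a closed-shell oxygen transfer that should ignore the isolated trisubstituted alkenes, the potassium counter-ion disfavours addition to the released sulfonimine, and the cold acidic quench should return the closed hemiketal, racemic at a centre that is erased later.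

Step 5
Reactants: 6 (±)-2-[(2E,6E)-farnesyl]-2-hydroxy-6-(tert-butyldimethylsilyloxy)benzofuran-3(2H)-one
Product: 7 (±)-2-[(2E,6E)-farnesyl]-2,6-dihydroxybenzofuran-3(2H)-one
Conditions: Bu4NF (1.1 equiv), AcOH (1.5 equiv), THF, 0 °C
Reagents that add atoms: none
Why: Fluoride-induced cleavage of an aryl silyl ether para to a carbonyl is fast, and the acetic acid buffer protonates the phenoxide as it forms, so the hemiketal and the skipped alkene should not meet free base.

Step 6
Reactants: 7 (±)-2-[(2E,6E)-farnesyl]-2,6-dihydroxybenzofuran-3(2H)-one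
Product: 9 (2R,4E,8E)-1-(2,4-dihydroxyphenyl)-2-hydroxy-5,9,13-trimethyltetradeca-4,8,12-trien-1-one (target), via open-chain 1,2-diketone 8 (not isolated)
Conditions: RuCl(p-cymene)[(R,R)-TsDPEN] (2 mol%), HCO2H/Et3N 5:2 (about 3 equiv HCO2H), degassed EtOAc, 0 to 10 °C, Ar; stopped after one hydride equivalent (HPLC)
Reagents that add atoms: none
Why: Proposed new method: hemiketal 7 should open reversibly at the O1–C2 bond under acid-base catalysis by the formate buffer to the achiral diketone 8, which erases C2 continually (Curtin–Hammett), and the Ru–H/N–H species formed from the precatalyst and formate should pass hydride and proton to the C2 carbonyl of 8 through an outer-sphere six-membered transition state; the closest known reaction type is Noyori–Ikariya transfer hydrogenation of 1-aryl-1,2-diketones, which halts at the 2-hydroxy-1-aryl ketone at low temperature, and what is new is feeding the diketone from a 2-hydroxybenzofuranone hemiketal that carries a skipped alkene. No ring is closed; the furanone ring is opened by cleavage of O1–C2, which releases the C2′ phenol. The single stereocentre C2 is set by the catalyst alone: with the aroyl group in the place normally taken by the aryl group of an aryl alkyl ketone, the (R,R)-TsDPEN complex is predicted to deliver hydride to the face that gives R, so both enantiomers of 7 converge (the sense is to be checked on the first run and the (S,S) complex used if it is reversed). Site selectivity for the alkyl-side carbonyl is needed and should be secured by the 2,4-dihydroxyaroyl group, whose ortho and para oxygen donors and internal hydrogen bond deactivate the C1 carbonyl of 8 and of 9, while the C3 ketone of closed 7 is shielded by the fully substituted C2. Face selectivity rests on the catalyst telling the planar aroyl group from the farnesyl CH2. The cold, buffered and diluted formate medium should leave the trisubstituted alkenes and the new carbinol untouched, and no later step exists in which the carbinol could racemise.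

Compound list
1 | 6-hydroxybenzofuran-3(2H)-one | Oc1ccc2C(=O)COc2c1 | starting material
2 | 6-(tert-butyldimethylsilyloxy)benzofuran-3(2H)-one | CC(C)(C)[Si](C)(C)Oc1ccc2C(=O)COc2c1 | intermediate
3 | (2E,6E)-farnesol | CC(C)=CCC/C(C)=C/CC/C(C)=C/CO | starting material
4 | (2E,6E)-farnesyl bromide | CC(C)=CCC/C(C)=C/CC/C(C)=C/CBr | intermediate
5 | (±)-2-[(2E,6E)-farnesyl]-6-(tert-butyldimethylsilyloxy)benzofuran-3(2H)-one | CC(C)=CCC/C(C)=C/CC/C(C)=C/CC1Oc2cc(O[Si](C)(C)C(C)(C)C)ccc2C1=O | intermediate
6 | (±)-2-[(2E,6E)-farnesyl]-2-hydroxy-6-(tert-butyldimethylsilyloxy)benzofuran-3(2H)-one | CC(C)=CCC/C(C)=C/CC/C(C)=C/CC1(O)Oc2cc(O[Si](C)(C)C(C)(C)C)ccc2C1=O | intermediate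
7 | (±)-2-[(2E,6E)-farnesyl]-2,6-dihydroxybenzofuran-3(2H)-one | CC(C)=CCC/C(C)=C/CC/C(C)=C/CC1(O)Oc2cc(O)ccc2C1=O | intermediate
8 | (4E,8E)-1-(2,4-dihydroxyphenyl)-5,9,13-trimethyltetradeca-4,8,12-triene-1,2-dione (open-chain tautomer, not isolated) | CC(C)=CCC/C(C)=C/CC/C(C)=C/CC(=O)C(=O)c1ccc(O)cc1O | intermediate
9 | (2R,4E,8E)-1-(2,4-dihydroxyphenyl)-2-hydroxy-5,9,13-trimethyltetradeca-4,8,12-trien-1-one | CC(C)=CCC/C(C)=C/CC/C(C)=C/C[C@@H](O)C(=O)c1ccc(O)cc1O | target

Total step count: 6. Longest linear sequence: 5 steps (steps 1, 3, 4, 5, 6 from 1; equally steps 2, 3, 4, 5, 6 from 3).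

Steps most likely to fail

Step 6. The ring-chain opening may be too slow under the buffered conditions, hydride may go to the wrong carbonyl or a second time to give the diol, the C4=C5 alkene may migrate into conjugation through the dienol of the open diketone, or face selectivity may be poor. The fallback is a reagent-controlled asymmetric enolate hydroxylation of an open-chain ketone, which is known chemistry; it sets out from 4 and returns at 9. Bought 2′,4′-dihydroxyacetophenone would be bis-silylated (TBSOTf, 2,6-lutidine, CH2Cl2) to 1-[2,4-bis(tert-butyldimethylsilyloxy)phenyl]ethan-1-one F1. Its lithium enolate (LiN(iPr)2, THF, −78 °C, ketone in excess) would be alkylated with 4 to (4E,8E)-1-[2,4-bis(tert-butyldimethylsilyloxy)phenyl]-5,9,13-trimethyltetradeca-4,8,12-trien-1-one F2. The Z sodium enolate of F2 (NaN(SiMe3)2, THF, −78 °C) would be hydroxylated with an enantiopure (camphorsulfonyl)oxaziridine to (2R,4E,8E)-1-[2,4-bis(tert-butyldimethylsilyloxy)phenyl]-2-hydroxy-5,9,13-trimethyltetradeca-4,8,12-trien-1-one F3. The (−)-reagent is expected to give R by analogy with simple aryl alkyl ketone enolates, which is to be confirmed. Bu4NF/AcOH in THF at 0 °C would then give 9, and any shortfall in enantiomeric purity would be made up on a chiral stationary phase.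

Step 3. The ambident aromatic enolate may alkylate on oxygen, the product may be alkylated a second time at C2, or ketone 2 may self-condense. The fallback replaces the enolate by an aza-enolate, which cannot O-alkylate and stops at monoalkylation; it sets out from 2 and returns at 5. Ketone 2 would be condensed with 1,1-dimethylhydrazine (cat. AcOH, toluene, 4 Å sieves, 60 °C) to 6-(tert-butyldimethylsilyloxy)benzofuran-3(2H)-one N,N-dimethylhydrazone F4. Deprotonation (LiN(iPr)2, THF, −78 °C) and alkylation with 4 would give 2-[(2E,6E)-farnesyl]-6-(tert-butyldimethylsilyloxy)benzofuran-3(2H)-one N,N-dimethylhydrazone F5. Two-phase hydrolysis (saturated aqueous oxalic acid, Et2O, rt) would release 5.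

Step 4. The ring-opened diketone alkoxide may suffer base-induced alkene migration, the enolate may add to the sulfonimine, or the aryl silyl ether may be lost to the liberated phenoxide. The fallback changes the oxygen source to dioxygen and passes through a hydroperoxide; it sets out from 5 and returns at 6. The potassium enolate of 5 (KN(SiMe3)2, THF, −78 °C) would be exposed to dry O2 in the presence of P(OEt)3, so that (±)-2-[(2E,6E)-farnesyl]-2-hydroperoxy-6-(tert-butyldimethylsilyloxy)benzofuran-3(2H)-one F6 is reduced by the phosphite as it forms and gives 6 after a cold AcOH quench.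

Further compounds
F1 | step 6 | 1-[2,4-bis(tert-butyldimethylsilyloxy)phenyl]ethan-1-one | CC(=O)c1ccc(O[Si](C)(C)C(C)(C)C)cc1O[Si](C)(C)C(C)(C)C
F2 | step 6 | (4E,8E)-1-[2,4-bis(tert-butyldimethylsilyloxy)phenyl]-5,9,13-trimethyltetradeca-4,8,12-trien-1-one | CC(C)=CCC/C(C)=C/CC/C(C)=C/CCC(=O)c1ccc(O[Si](C)(C)C(C)(C)C)cc1O[Si](C)(C)C(C)(C)C
F3 | step 6 | (2R,4E,8E)-1-[2,4-bis(tert-butyldimethylsilyloxy)phenyl]-2-hydroxy-5,9,13-trimethyltetradeca-4,8,12-trien-1-one | CC(C)=CCC/C(C)=C/CC/C(C)=C/C[C@@H](O)C(=O)c1ccc(O[Si](C)(C)C(C)(C)C)cc1O[Si](C)(C)C(C)(C)C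
F4 | step 3 | 6-(tert-butyldimethylsilyloxy)benzofuran-3(2H)-one N,N-dimethylhydrazone | CN(C)N=C1COc2cc(O[Si](C)(C)C(C)(C)C)ccc21
F5 | step 3 | 2-[(2E,6E)-farnesyl]-6-(tert-butyldimethylsilyloxy)benzofuran-3(2H)-one N,N-dimethylhydrazone | CC(C)=CCC/C(C)=C/CC/C(C)=C/CC1Oc2cc(O[Si](C)(C)C(C)(C)C)ccc2C1=NN(C)C
F6 | step 4 | (±)-2-[(2E,6E)-farnesyl]-2-hydroperoxy-6-(tert-butyldimethylsilyloxy)benzofuran-3(2H)-one | CC(C)=CCC/C(C)=C/CC/C(C)=C/CC1(OO)Oc2cc(O[Si](C)(C)C(C)(C)C)ccc2C1=O
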